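**Strategy.** The piperidine is made from a furan. The N1–C2(CH3)–C3(O) amino-alcohol edge of the ring, together with C6 next to nitrogen, maps onto (R)-1-(furan-2-yl)ethylamine: the carbinamine carbon is C2, furan C2 is C3, furan C3 and C4 are C4 and C5, furan C5 is C6. An aza-Achmatowicz oxidative rearrangement of the N-tert-butanesulfinyl amine, in which the peracid also converts the auxiliary into a tert-butylsulfonyl (Bus) protecting group, expands the five-membered furan into the six-membered dihydropyridinone with C3 as ketone and C6 as N,O-acetal. C6 is then allylated cis to the axial methyl, C3 is reduced cis, and cross-metathesis completes the chain.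

Key step: step 2

Remark: Bus = tert-butylsulfonyl. The C6 configuration of hemiaminals 7 and 8 is left open (epimer mixture), since both epimers give the same iminium ion 9. 2-Acetylfuran, (R)-2-methylpropane-2-sulfinamide and 11-bromoundec-1-ene are taken as commercial.

**Route**

Step 1
Reactants: 1 2-acetylfuran; 2 (R)-2-methylpropane-2-sulfinamide
Product: 4 (R)-N-[(1R)-1-(furan-2-yl)ethyl]-2-methylpropane-2-sulfinamide, via N-sulfinyl ketimine 3 (not isolated)
Conditions: Ti(OEt)4 (2 equiv), THF, 65 °C; then NaBH4, −48 °C to rt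
Reagents that add atoms: none
Why: Ti(OEt)4-mediated condensation followed by in-situ borohydride reduction (sulfinyl-imine reductive amination) should deliver hydride through a six-membered transition state in which boron is held by the sulfinyl oxygen, so the (R)-sulfinyl group sets the (R)-carbinamine centre (future C2); the minor diastereomer is to be removed by chromatography, because after step 2 it would become the enantiomer.

Step 2
Reactants: 4 (R)-N-[(1R)-1-(furan-2-yl)ethyl]-2-methylpropane-2-sulfinamide
Product: 7 (2R)-1-(tert-butylsulfonyl)-6-hydroxy-2-methyl-1,6-dihydropyridin-3(2H)-one, via Bus sulfonamide 5 (not isolated), via cis-enedione 6 (not isolated)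
Conditions: mCPBA (2.3 equiv), CH2Cl2, 0 °C to rt
Reagents that add atoms: mCPBA, OOC(=O)c1cccc(Cl)c1
Why: The peracid should first oxidise the sulfinyl sulfur to the sulfonyl group (5) and then epoxidise the electron-rich furan, which opens to cis-enedione 6 (furan C2 becomes the C3 ketone, furan C5 an aldehyde); the sulfonamide N–H then adds to that aldehyde, so the five-membered furan is replaced by the six-membered N1/C2–C6 ring. The closest known reaction type is the aza-Achmatowicz oxidative rearrangement of N-sulfonyl 1-(2-furyl)alkylamines, run here together with the known peracid oxidation of tert-butanesulfinamides to Bus sulfonamides. The ring closes by 6-exo-trig addition of nitrogen to the C6 aldehyde carbonyl. The only new stereocentre, the C6 hemiaminal carbon, is under thermodynamic (anomeric and A(1,3)) control and is erased in step 4, while C2 is untouched because no bond to it is broken. The step needs oxidation of the furan without further oxidation of the product, which the electron-poor enone secures, and the Z geometry needed for cyclisation is inherited from the furan ring.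

Step 3
Reactants: 7 (2R)-1-(tert-butylsulfonyl)-6-hydroxy-2-methyl-1,6-dihydropyridin-3(2H)-one
Product: 8 (2R)-1-(tert-butylsulfonyl)-6-hydroxy-2-methylpiperidin-3-one
Conditions: H2 (1 atm), Pd/C (10%), EtOAc, rt
Reagents that add atoms: none
Why: Heterogeneous catalytic hydrogenation should saturate the electron-poor C4=C5 enone bond much faster than it touches the ketone or the sulfonamide, giving the chair-capable ring needed for stereoelectronic control in step 4.

Step 4
Reactants: 8 (2R)-1-(tert-butylsulfonyl)-6-hydroxy-2-methylpiperidin-3-one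
Product: 10 (2R,6R)-1-(tert-butylsulfonyl)-2-methyl-6-(prop-2-en-1-yl)piperidin-3-one, via N-sulfonyliminium ion 9 (not isolated)
Conditions: allyltrimethylsilane (3 equiv), BF3·OEt2 (2.5 equiv), CH2Cl2, −78 to 0 °C
Reagents that add atoms: allyltrimethylsilane, C=CC[Si](C)(C)C
Why: BF3·OEt2 should ionise the hemiaminal to N-sulfonyliminium ion 9, which the allylsilane attacks at C6 (Hosomi–Sakurai-type N-sulfonyliminium allylation); A(1,3) strain with the sulfonyl group holds the C2 methyl axial, and axial attack through a chair-like transition state places the allyl group cis to it.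

Step 5
Reactants: 10 (2R,6R)-1-(tert-butylsulfonyl)-2-methyl-6-(prop-2-en-1-yl)piperidin-3-one
Product: 11 (2R,3R,6R)-1-(tert-butylsulfonyl)-2-methyl-6-(prop-2-en-1-yl)piperidin-3-ol
Conditions: NaBH4, MeOH, −40 to 0 °C
Reagents that add atoms: none
Why: Borohydride reduction of the ketone should occur by axial attack at C3 from the face opposite the adjacent axial C2 methyl, so the hydroxyl ends up equatorial and cis to the methyl (all-cis ring).

Step 6
Reactants: 11 (2R,3R,6R)-1-(tert-butylsulfonyl)-2-methyl-6-(prop-2-en-1-yl)piperidin-3-ol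
Product: 12 (2R,3R,6R)-1-(tert-butylsulfonyl)-2-methyl-6-(prop-2-en-1-yl)piperidin-3-yl acetate
Conditions: Ac2O, pyridine, DMAP (cat.), CH2Cl2, rt
Reagents that add atoms: acetic anhydride, CC(=O)OC(C)=O
Why: DMAP-catalysed acylation of the secondary alcohol; the sulfonamide nitrogen has no N–H, so only oxygen is acetylated.

Step 7
Reactants: 13 11-bromoundec-1-ene
Product: 15 tridec-12-en-2-one, via undec-10-enylmagnesium bromide 14 (not isolated)
Conditions: Mg turnings, I2 (cat.), THF, reflux; then N-methoxy-N-methylacetamide, 0 °C; 1 M HCl work-up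
Reagents that add atoms: N-methoxy-N-methylacetamide, CC(=O)N(C)OC; magnesium, [Mg] (kept only in intermediate 14)
Why: Grignard formation followed by Weinreb ketone synthesis; the magnesium chelate of the tetrahedral adduct prevents over-addition and collapses to the methyl ketone on acidic work-up.

Step 8
Reactants: 12 (2R,3R,6R)-1-(tert-butylsulfonyl)-2-methyl-6-(prop-2-en-1-yl)piperidin-3-yl acetate; 15 tridec-12-en-2-one (3 equiv)
Product: 16 (2R,3R,6R)-1-(tert-butylsulfonyl)-2-methyl-6-(13-oxotetradec-2-en-1-yl)piperidin-3-yl acetate (E/Z mixture)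
Conditions: second-generation Grubbs catalyst RuCl2(=CHPh)(PCy3)(H2IMes) (5 mol %), 1,4-benzoquinone (10 mol %), CH2Cl2, 40 °C
Reagents that add atoms: none
Why: Olefin cross-metathesis between two unhindered terminal alkenes, driven by loss of ethylene and the excess of 15; the non-basic sulfonamide does not bind ruthenium, and the alkene geometry is irrelevant because the bond is hydrogenated next.

Step 9
Reactants: 16 (2R,3R,6R)-1-(tert-butylsulfonyl)-2-methyl-6-(13-oxotetradec-2-en-1-yl)piperidin-3-yl acetate
Product: 17 (2R,3R,6S)-1-(tert-butylsulfonyl)-2-methyl-6-(13-oxotetradecyl)piperidin-3-yl acetate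
Conditions: H2 (1 atm), Pd/C (10%), EtOAc, rt
Reagents that add atoms: none
Why: Catalytic hydrogenation of the isolated disubstituted alkene; the ketone, the acetate and the Bus group should be inert and no stereocentre is affected (the C6 descriptor changes only through priorities).

Step 10
Reactants: 17 (2R,3R,6S)-1-(tert-butylsulfonyl)-2-methyl-6-(13-oxotetradecyl)piperidin-3-yl acetate
Product: 18 (2R,3R,6S)-2-methyl-6-(13-oxotetradecyl)piperidin-3-yl acetate, (−)-3-O-acetylspectaline
Conditions: TfOH (0.1 M, 3 equiv), anisole (10 equiv), CH2Cl2, 0 °C; then aq. NaHCO3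
Reagents that add atoms: none
Why: Acidolysis of the tert-butylsulfonamide: protonation releases the tert-butyl cation (trapped by anisole) and the resulting aminosulfinic acid loses SO2, a known cleavage for Bus groups on secondary amines under anhydrous conditions that should leave acetate and ketone untouched; bicarbonate work-up gives the free base.

**Compound list**

1 | 2-acetylfuran | CC(=O)c1ccco1 | starting material
2 | (R)-2-methylpropane-2-sulfinamide | CC(C)(C)[S@@](=O)N | starting material
3 | (R,E)-N-[1-(furan-2-yl)ethylidene]-2-methylpropane-2-sulfinamide (not isolated) | C/C(=N\[S@](=O)C(C)(C)C)c1ccco1 | intermediate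
4 | (R)-N-[(1R)-1-(furan-2-yl)ethyl]-2-methylpropane-2-sulfinamide | C[C@@H](N[S@](=O)C(C)(C)C)c1ccco1 | intermediate
5 | N-[(1R)-1-(furan-2-yl)ethyl]-2-methylpropane-2-sulfonamide (not isolated) | C[C@@H](NS(=O)(=O)C(C)(C)C)c1ccco1 | intermediate
6 | (2Z,5R)-5-[(tert-butylsulfonyl)amino]-4-oxohex-2-enal (not isolated) | C[C@@H](NS(=O)(=O)C(C)(C)C)C(=O)/C=C\C=O | intermediate
7 | (2R)-1-(tert-butylsulfonyl)-6-hydroxy-2-methyl-1,6-dihydropyridin-3(2H)-one (C6 epimers) | O=C1C=CC(O)N(S(=O)(=O)C(C)(C)C)[C@@H]1C | intermediate
8 | (2R)-1-(tert-butylsulfonyl)-6-hydroxy-2-methylpiperidin-3-one (C6 epimers) | O=C1CCC(O)N(S(=O)(=O)C(C)(C)C)[C@@H]1C | intermediate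
9 | (2R)-1-(tert-butylsulfonyl)-2-methyl-3-oxo-2,3,4,5-tetrahydropyridin-1-ium (not isolated) | C[C@@H]1C(=O)CCC=[N+]1S(=O)(=O)C(C)(C)C | intermediate
10 | (2R,6R)-1-(tert-butylsulfonyl)-2-methyl-6-(prop-2-en-1-yl)piperidin-3-one | C=CC[C@H]1CCC(=O)[C@@H](C)N1S(=O)(=O)C(C)(C)C | intermediate
11 | (2R,3R,6R)-1-(tert-butylsulfonyl)-2-methyl-6-(prop-2-en-1-yl)piperidin-3-ol | C=CC[C@H]1CC[C@@H](O)[C@@H](C)N1S(=O)(=O)C(C)(C)C | intermediate
12 | (2R,3R,6R)-1-(tert-butylsulfonyl)-2-methyl-6-(prop-2-en-1-yl)piperidin-3-yl acetate | C=CC[C@H]1CC[C@@H](OC(C)=O)[C@@H](C)N1S(=O)(=O)C(C)(C)C | intermediate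
13 | 11-bromoundec-1-ene | C=CCCCCCCCCCBr | starting material
14 | undec-10-enylmagnesium bromide (not isolated) | C=CCCCCCCCCC[Mg]Br | intermediate
15 | tridec-12-en-2-one | CC(=O)CCCCCCCCCC=C | intermediate
16 | (2R,3R,6R)-1-(tert-butylsulfonyl)-2-methyl-6-(13-oxotetradec-2-en-1-yl)piperidin-3-yl acetate (E/Z mixture) | CC(=O)CCCCCCCCCC=CC[C@H]1CC[C@@H](OC(C)=O)[C@@H](C)N1S(=O)(=O)C(C)(C)C | intermediate
17 | (2R,3R,6S)-1-(tert-butylsulfonyl)-2-methyl-6-(13-oxotetradecyl)piperidin-3-yl acetate | CC(=O)CCCCCCCCCCCC[C@H]1CC[C@@H](OC(C)=O)[C@@H](C)N1S(=O)(=O)C(C)(C)C | intermediate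
18 | (2R,3R,6S)-2-methyl-6-(13-oxotetradecyl)piperidin-3-yl acetate, (−)-3-O-acetylspectaline | CC(=O)CCCCCCCCCCCC[C@H]1CC[C@@H](OC(C)=O)[C@@H](C)N1 | target

**Totals.** Total step count: 10. Longest linear sequence: 9 steps (steps 1–6 and 8–10); step 7 makes the side-chain partner.

**Steps most likely to fail**

1. Step 4. The free hemiaminal may open to its aldehyde form and be allylated there, the ketone may compete for the Lewis acid, and the keto-iminium ion may enolise towards C2, eroding the cis relationship. The fallback reorders events so that the allylation runs on a ring with neither ketone nor free hydroxyl. It sets out from 8: MeOH/PPTS exchanges the hemiaminal hydroxyl for methoxy to give (2R)-1-(tert-butylsulfonyl)-6-methoxy-2-methylpiperidin-3-one F1. NaBH4 in MeOH reduces the ketone anti to the axial methyl to give (2R,3R)-1-(tert-butylsulfonyl)-6-methoxy-2-methylpiperidin-3-ol F2. Ac2O/pyridine/DMAP gives (2R,3R)-1-(tert-butylsulfonyl)-6-methoxy-2-methylpiperidin-3-yl acetate F3. Allyltrimethylsilane/BF3·OEt2 in CH2Cl2 at −78 °C then ionises only the N,O-acetal and should give 12, where the route is rejoined (steps 4 to 6 are replaced).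

2. Step 2. Furan oxidation may outrun sulfur oxidation, leaving an acid-labile N-sulfinyl hemiaminal that loses the auxiliary, or excess peracid may degrade the product. The fallback separates the two oxidations and uses a different furan oxidant. It sets out from 4: mCPBA (1.05 equiv, −20 °C) oxidises only sulfur and Bus sulfonamide 5 is isolated. N-Bromosuccinimide in NaHCO3-buffered THF–H2O at 0 °C then oxidises the furan by bromonium-initiated 2,5-hydroxylation instead of epoxidation and gives 7, where the route is rejoined (no further compound, F0).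

3. Step 8. Homodimerisation of either partner may dominate, and ruthenium hydride species may migrate the double bond before metathesis, giving chain-shortened homologues that cannot be separated after hydrogenation. The fallback builds the chain by sp3–sp3 coupling and installs the ketone by oxidation. It sets out from 12: 9-BBN in THF hydroborates the allyl group to (2R,3R,6S)-6-[3-(9-borabicyclo[3.3.1]nonan-9-yl)propyl]-1-(tert-butylsulfonyl)-2-methylpiperidin-3-yl acetate F4, used without isolation. Alkyl–alkyl Suzuki–Miyaura coupling with bromide 13 (Pd(OAc)2, PCy3, K3PO4·H2O, THF, rt) gives (2R,3R,6S)-1-(tert-butylsulfonyl)-2-methyl-6-(tetradec-13-en-1-yl)piperidin-3-yl acetate F5. Wacker oxidation (PdCl2, CuCl, O2, DMF–H2O) of the terminal alkene gives methyl ketone 17, where the route is rejoined (steps 8 and 9 are replaced).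

**Further compounds**

F1 | step 4 | (2R)-1-(tert-butylsulfonyl)-6-methoxy-2-methylpiperidin-3-one | O=C1CCC(OC)N(S(=O)(=O)C(C)(C)C)[C@@H]1C
F2 | step 4 | (2R,3R)-1-(tert-butylsulfonyl)-6-methoxy-2-methylpiperidin-3-ol | COC1CC[C@@H](O)[C@@H](C)N1S(=O)(=O)C(C)(C)C
F3 | step 4 | (2R,3R)-1-(tert-butylsulfonyl)-6-methoxy-2-methylpiperidin-3-yl acetate | COC1CC[C@@H](OC(C)=O)[C@@H](C)N1S(=O)(=O)C(C)(C)C
F0 | step 2 | none | none
F4 | step 8 | (2R,3R,6S)-6-[3-(9-borabicyclo[3.3.1]nonan-9-yl)propyl]-1-(tert-butylsulfonyl)-2-methylpiperidin-3-yl acetate | B2(CCC[C@H]1CC[C@@H](OC(C)=O)[C@@H](C)N1S(=O)(=O)C(C)(C)C)C3CCCC2CCC3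
F5 | step 8 | (2R,3R,6S)-1-(tert-butylsulfonyl)-2-methyl-6-(tetradec-13-en-1-yl)piperidin-3-yl acetate | C=CCCCCCCCCCCCC[C@H]1CC[C@@H](OC(C)=O)[C@@H](C)N1S(=O)(=O)C(C)(C)C
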